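The numbers in the tables are simulated for an exercise; scatter was added.

I chose to answer your quick question by counting half-lives, and I set your hunch, that south at 48 °C goes on losing target through the whole 1.0 h, against that count.

| setting | oak | larch | alder | south-west | south | east |
|---|---|---|---|---|---|---|
| starting material | 0.30 M | 0.30 M | 0.30 M | 0.30 M | 0.30 M | 0.30 M |
| reagent | 1.2 equiv | 1.2 equiv | 2.4 equiv | 1.20 equiv | 1.20 equiv | 1.20 equiv |
| second substrate | 0.50 equiv | 0.75 equiv | 1 equiv | 1.00 equiv | 1.00 equiv | 1.00 equiv |
| temperature | 35 °C | 48 °C | 35 °C | 40 °C | 48 °C | 56 °C |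
| remark | run made earlier | run made earlier | run made earlier |  |  |  |
| time |  |  |  | 1.0 h | 1.0 h | 1.0 h |

| run | time / min | target / % | starting material / % |
|---|---|---|---|
| oak | 3.00 | 31.0 | 59.4 |
| oak | 5.00 | 37.1 | 50.2 |
| oak | 8.00 | 38.1 | 42.7 |
| oak | 12.0 | 36.8 | 38.3 |
| oak | 20.0 | 31.3 | 34.1 |
| oak | 40.0 | 23.9 | 29.1 |
| larch | 3.00 | 21.0 | 53.7 |
| larch | 5.00 | 18.4 | 50.4 |
| larch | 8.00 | 15.8 | 48.1 |
| larch | 12.0 | 13.7 | 46.3 |
| larch | 20.0 | 13.8 | 45.0 |
| larch | 40.0 | 13.7 | 45.3 |
| alder | 8.00 | 52.5 | 23.7 |
| alder | 15.0 | 45.9 | 19.5 |
| alder | 20.0 | 40.3 | 17.0 |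
| alder | 30.0 | 34.3 | 15.2 |
| alder | 40.0 | 29.7 | 14.1 |

(readings scatter by 0.3 percentage points)

* which of the two there is more of at the end, south-west (cross product / target)
* which of the two there is more of at the end, south (cross product / target)
* which of the two there is more of at the end, east (cross product / target)
* amount of target at the end, in percent of the starting material charged, south-west
* amount of target at the end, in percent of the starting material charged, south
* amount of target at the end, in percent of the starting material charged, east



1. Larch ran at the same temperature as south, so I read the clock there. Its starting material levelled off near 45.3%, and its distance from that last reading fell from 8.4 percentage points at 3.00 min to 2.8 points at 8.00 min.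

2. Those two readings gave 3.15 min as the time in which that distance halves. I called this the levelling half-life, an apparent first-order half-life.

3. The 1.0 h of south holds 19.0 of these, so the time is far longer than the clock. By 0.500 h, 9.51 had passed, and the reckoned distance left was 0.022 points, less than the scatter of 0.3 points. So I treated the end of south as a plateau, against your hunch. Larch agreed: its target read 13.7% at 12.0 min and 13.7% at 40.0 min.

4. South carries more second substrate than larch, so I committed to south ending below the 13.7% of larch.

5. The forecast named cross product as the larger in all flasks and gave target 16% (11% to 22%) in south-west, 11% (8% to 14%) in south and 7% (4% to 11%) in east, expecting in hotter runs that “a larger share of what converts goes on to cross product”.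

South-west ended with 11.6% of target, south with 10.4% and east with 7.82%, each with more cross product than target, at 32.8%, 32.8% and 33.1%.

    starting material + second substrate → cross product (k = 0.00792 M⁻¹ s⁻¹, Ea = 71.0 kJ mol⁻¹)
    starting material + reagent ⇌ target (K = 6.20 M⁻¹, k = 0.0146 M⁻¹ s⁻¹, Ea = 60.0 kJ mol⁻¹, ΔH = −84.0 kJ mol⁻¹)
    target ⇌ isomer of the product (K = 2.00, k = 0.00103 s⁻¹, Ea = 86.0 kJ mol⁻¹, ΔH = −45.0 kJ mol⁻¹)
    second substrate + reagent → second product (k = 0.0176 M⁻¹ s⁻¹, Ea = 67.0 kJ mol⁻¹)
    (constants at 40 °C)

Left ten times as long, south still held 10.4% of target at 10.0 h. With 9.51 levelling half-lives of 3.15 min behind it at 0.500 h, south showed starting material of 43.3% there and 43.2% at the end. East ran at 56 °C, hotter than the 48 °C at which that clock was read, so I gave it no count; its starting material read 52.3% at 0.500 h and 52.3% at the end.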